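**Retrosynthetic overview**
- Target 17 ⇐ Schenck ene reaction of singlet oxygen on the 7(11)-en-8-one angelate 16 (forms C11–OO, moves the alkene to C6=C7) ⇐ angeloylation of diol 13 with angelic acid 14.
- Enone 13 ⇐ the lactone carbons C11–C13 of the isoalantolactone series: lactone to 8,12-diol, C12 deoxygenated through its allylic acetate, C8 oxidised, alkene moved into conjugation.
- C4 carbinol (α-OH, β-CH3) ⇐ hydride opening at C15 of spiro-epoxide 6 ⇐ α-face epoxidation of the exocyclic C4=C15 alkene of silyl ether 5 ⇐ isoalantolactone 1 (C3 allylic oxidation, oxidation/reduction to the 3β-alcohol, silylation).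
- Feature the plan rests on: 1 already holds the trans-fused ring A (C1–C5, C10) and ring B (C5–C10) with 5α-H and the axial 10β-methyl, the C8 oxygen, and the exocyclic C4=C15 alkene on ring A. The axial C10 methyl screens the β face of that alkene.
- Ring order: rings A and B are bought with 1. The only ring made is the C4/C15 oxirane (step 5), opened in step 7. The lactone ring is opened in step 6.

Key step: step 5

Assumption (chemistry): step 1 is taken to give mainly the axial 3α-alcohol, drawn as 2; any 3β epimer formed alongside is carried into step 2, where both converge on ketone 3.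

**Route**

Step 1
Reactants: 1 isoalantolactone
Product: 2 3α-hydroxyisoalantolactone
Conditions: SeO2 (cat.), t-BuOOH, CH2Cl2, rt
Reagents that add atoms: tert-butyl hydroperoxide CC(C)(C)OO (oxygen source, relayed through selenium dioxide O=[Se]=O)
Why: Riley allylic oxidation, in which an ene reaction of SeO2 at the electron-rich C4=C15 alkene and a [2,3]-sigmatropic shift place oxygen on the secondary allylic carbon C3 and restore the exocyclic alkene, while the electron-poor lactone methylene does not react and the C3 configuration is erased in step 2.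

Step 2
Reactants: 2 3α-hydroxyisoalantolactone
Product: 3 3-oxoisoalantolactone
Conditions: Dess–Martin periodinane, CH2Cl2, rt
Reagents that add atoms: none
Why: Dess–Martin oxidation of a secondary allylic alcohol under near-neutral conditions should give the exocyclic enone without touching the lactone, and either C3 epimer gives the same ketone.

Step 3
Reactants: 3 3-oxoisoalantolactone
Product: 4 3β-hydroxyisoalantolactone
Conditions: NaBH4, CeCl3·7H2O, MeOH, −78 °C
Reagents that add atoms: none
Why: Luche reduction, in which the hard cerium-activated methoxyborohydride adds 1,2 to the ketone faster than it adds to the methylene lactone, and axial hydride delivery from the α face (only axial hydrogens at C1 and C5 on that side) sets the equatorial 3β-alcohol.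

Step 4
Reactants: 4 3β-hydroxyisoalantolactone
Product: 5 3β-(tert-butyldimethylsilyloxy)isoalantolactone
Conditions: TBSCl, imidazole, DMF, rt
Reagents that add atoms: tert-butyldimethylsilyl chloride CC(C)(C)[Si](C)(C)Cl
Why: Standard imidazole-mediated silylation of an unhindered equatorial secondary alcohol, which removes any hydroxyl direction from the epoxidation and protects C3–OH through the hydride steps.

Step 5
Reactants: 5 3β-(tert-butyldimethylsilyloxy)isoalantolactone
Product: 6 3β-(tert-butyldimethylsilyloxy)-4α,15-epoxyisoalantolactone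
Conditions: dimethyldioxirane (acetone solution, 1.2 equiv), CH2Cl2, −20 → 0 °C
Reagents that add atoms: dimethyldioxirane CC1(C)OO1
Why: Dimethyldioxirane transfers one oxygen atom to the C4=C15 alkene through a concerted spiro transition state, and the closest known reaction type is the peracid (Prilezhaev) or dioxirane epoxidation of 4(15)-eudesmenes. The oxirane, the only ring made in the route, closes in that single event by syn formation of the C4–O and C15–O bonds, with no open intermediate and no separate cyclisation. The new stereocentre C4 is set by the axial C10 methyl, which lies 1,3-diaxial to the β side of C4 and so sends oxygen to the α (equatorial) side, leaving C15 axial. The step needs face selectivity (α over β) and site selectivity (C4=C15 over C11=C13). The first rests on the angular methyl, helped by the equatorial C3 silyloxy group, which lies near the alkene plane, covers neither face and cannot hydrogen-bond to the oxidant. The second rests on electronics, since the dioxirane is electrophilic and the conjugated lactone methylene is electron-poor, and the neutral acid-free medium keeps the spiro-epoxide from rearranging.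

Step 6
Reactants: 6 3β-(tert-butyldimethylsilyloxy)-4α,15-epoxyisoalantolactone
Product: 7 3β-(tert-butyldimethylsilyloxy)-4α,15-epoxyeudesm-11(13)-ene-8β,12-diol
Conditions: i-Bu2AlH (4 equiv), CH2Cl2, −78 → −30 °C; aq. potassium sodium tartrate
Reagents that add atoms: none
Why: i-Bu2AlH reduces α-methylene lactones by 1,2-hydride addition without conjugate reduction, giving the allylic 1,4-diol with C7 and C8 unchanged, and at low temperature the hindered spiro-epoxide and the silyl ether should not be attacked.

Step 7
Reactants: 7 3β-(tert-butyldimethylsilyloxy)-4α,15-epoxyeudesm-11(13)-ene-8β,12-diol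
Product: 8 3β-(tert-butyldimethylsilyloxy)eudesm-11(13)-ene-4α,8β,12-triol
Conditions: LiEt3BH (4 equiv), THF, 0 → 45 °C; H2O
Reagents that add atoms: none
Why: SN2 hydride opening of the epoxide by the strongly nucleophilic LiEt3BH at the unsubstituted carbon C15, so the C4–O bond made in step 5 is kept and C4 ends with α-OH and an axial β-methyl, while the isolated 1,1-disubstituted alkene and the silyl ether are inert.

Step 8
Reactants: 8 3β-(tert-butyldimethylsilyloxy)eudesm-11(13)-ene-4α,8β,12-triol
Product: 9 12-acetoxy-3β-(tert-butyldimethylsilyloxy)eudesm-11(13)-ene-4α,8β-diol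
Conditions: Ac2O (1.1 equiv), pyridine, CH2Cl2, 0 °C
Reagents that add atoms: acetic anhydride CC(=O)OC(C)=O
Why: Kinetically selective acylation of the primary allylic hydroxyl over the axial 8β-hydroxyl (1,3-diaxial to the C10 methyl) and the tertiary 4α-hydroxyl, the acetate serving first as protecting group and then as leaving group.

Step 9
Reactants: 9 12-acetoxy-3β-(tert-butyldimethylsilyloxy)eudesm-11(13)-ene-4α,8β-diol
Product: 10 12-acetoxy-3β-(tert-butyldimethylsilyloxy)-4α-hydroxyeudesm-11(13)-en-8-one
Conditions: Dess–Martin periodinane, CH2Cl2, rt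
Reagents that add atoms: none
Why: Dess–Martin oxidation of the only remaining secondary alcohol (axial, hence readily oxidised), with the tertiary alcohol, acetate and silyl ether inert and no base present to move the β,γ-alkene.

Step 10
Reactants: 10 12-acetoxy-3β-(tert-butyldimethylsilyloxy)-4α-hydroxyeudesm-11(13)-en-8-one
Product: 11 3β-(tert-butyldimethylsilyloxy)-4α-hydroxy-7αH-eudesm-11(12)-en-8-one
Conditions: Pd(PPh3)4 (5 mol %), HCO2NH4, 1,4-dioxane, 80 °C
Reagents that add atoms: none
Why: Tsuji–Trost-type allylic hydrogenolysis, in which zerovalent palladium ionises the allylic acetate to a 2-substituted π-allyl complex and formate delivers hydride with loss of CO2; both allyl termini are CH2 groups, so either regiochemistry gives the same isopropenyl group, and the ketone is not reduced.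

Step 11
Reactants: 11 3β-(tert-butyldimethylsilyloxy)-4α-hydroxy-7αH-eudesm-11(12)-en-8-one
Product: 12 3β-(tert-butyldimethylsilyloxy)-4α-hydroxyeudesm-7(11)-en-8-one
Conditions: DBU, toluene, 60 °C
Reagents that add atoms: none
Why: Base-mediated β,γ to α,β alkene isomerisation through the C7 dienolate, protonated at the terminal carbon, should give mainly the more stable tetrasubstituted conjugated enone (the isopulegone to pulegone change); C7 becomes sp2 and neither C5 nor C10 is enolisable.

Step 12
Reactants: 12 3β-(tert-butyldimethylsilyloxy)-4α-hydroxyeudesm-7(11)-en-8-one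
Product: 13 3β,4α-dihydroxyeudesm-7(11)-en-8-one
Conditions: HF·pyridine, THF, 0 °C → rt
Reagents that add atoms: none
Why: Fluoride-driven Si–O cleavage under mildly acidic, non-basic conditions that leave the enone and the tertiary alcohol untouched.

Step 13
Reactants: 13 3β,4α-dihydroxyeudesm-7(11)-en-8-one; 14 angelic acid
Product: 16 3β-angeloyloxy-4α-hydroxyeudesm-7(11)-en-8-one, via angeloyl 2,4,6-trichlorobenzoyl anhydride 15 (not isolated)
Conditions: 14, 2,4,6-trichlorobenzoyl chloride, Et3N, toluene, rt; then 13, 75 °C
Reagents that add atoms: none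
Why: Yamaguchi-type esterification in which the secondary 3β-hydroxyl attacks the unhindered angeloyl carbonyl of the mixed anhydride while the tertiary 4α-hydroxyl stays free, and leaving out nucleophilic catalysts avoids the reversible conjugate addition that turns angelates into tiglates.

Step 14
Reactants: 16 3β-angeloyloxy-4α-hydroxyeudesm-7(11)-en-8-one
Product: 17 3β-angeloyloxy-11-hydroperoxy-4α-hydroxyeudesm-6-en-8-one (target)
Conditions: O2, tetraphenylporphyrin (cat.), CH2Cl2, visible light, 0 °C
Reagents that add atoms: dioxygen O=O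
Why: Schenck ene reaction of singlet oxygen with the s-cis tetrasubstituted enone, in which oxygen bonds to the β-carbon C11 and hydrogen is taken from the alkyl group geminal to the carbonyl (the axial 6β-H, aligned with the π system), the usual regiochemistry for α,β-unsaturated carbonyl compounds; this gives the tertiary hydroperoxide and the C6=C7 bond conjugated with C8=O, creates no stereocentre, and should leave the less reactive trisubstituted angelate alkene alone.

**Compound list**

1 | isoalantolactone | C=C1CCC[C@]2(C)C[C@H]3OC(=O)C(=C)[C@H]3C[C@@H]12 | starting material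
2 | 3α-hydroxyisoalantolactone | C=C1[C@H](O)CC[C@]2(C)C[C@H]3OC(=O)C(=C)[C@H]3C[C@@H]12 | intermediate
3 | 3-oxoisoalantolactone | C=C1C(=O)CC[C@]2(C)C[C@H]3OC(=O)C(=C)[C@H]3C[C@@H]12 | intermediate
4 | 3β-hydroxyisoalantolactone | C=C1[C@@H](O)CC[C@]2(C)C[C@H]3OC(=O)C(=C)[C@H]3C[C@@H]12 | intermediate
5 | 3β-(tert-butyldimethylsilyloxy)isoalantolactone | C=C1[C@@H](O[Si](C)(C)C(C)(C)C)CC[C@]2(C)C[C@H]3OC(=O)C(=C)[C@H]3C[C@@H]12 | intermediate
6 | 3β-(tert-butyldimethylsilyloxy)-4α,15-epoxyisoalantolactone | C1O[C@@]12[C@@H](O[Si](C)(C)C(C)(C)C)CC[C@]3(C)C[C@H]4OC(=O)C(=C)[C@H]4C[C@@H]23 | intermediate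
7 | 3β-(tert-butyldimethylsilyloxy)-4α,15-epoxyeudesm-11(13)-ene-8β,12-diol | C1O[C@@]12[C@@H](O[Si](C)(C)C(C)(C)C)CC[C@]3(C)C[C@@H](O)[C@@H](C(=C)CO)C[C@@H]23 | intermediate
8 | 3β-(tert-butyldimethylsilyloxy)eudesm-11(13)-ene-4α,8β,12-triol | C[C@@]1(O)[C@@H](O[Si](C)(C)C(C)(C)C)CC[C@]2(C)C[C@@H](O)[C@@H](C(=C)CO)C[C@@H]12 | intermediate
9 | 12-acetoxy-3β-(tert-butyldimethylsilyloxy)eudesm-11(13)-ene-4α,8β-diol | C[C@@]1(O)[C@@H](O[Si](C)(C)C(C)(C)C)CC[C@]2(C)C[C@@H](O)[C@@H](C(=C)COC(C)=O)C[C@@H]12 | intermediate
10 | 12-acetoxy-3β-(tert-butyldimethylsilyloxy)-4α-hydroxyeudesm-11(13)-en-8-one | C[C@@]1(O)[C@@H](O[Si](C)(C)C(C)(C)C)CC[C@]2(C)CC(=O)[C@@H](C(=C)COC(C)=O)C[C@@H]12 | intermediate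
11 | 3β-(tert-butyldimethylsilyloxy)-4α-hydroxy-7αH-eudesm-11(12)-en-8-one | C[C@@]1(O)[C@@H](O[Si](C)(C)C(C)(C)C)CC[C@]2(C)CC(=O)[C@@H](C(C)=C)C[C@@H]12 | intermediate
12 | 3β-(tert-butyldimethylsilyloxy)-4α-hydroxyeudesm-7(11)-en-8-one | C[C@@]1(O)[C@@H](O[Si](C)(C)C(C)(C)C)CC[C@]2(C)CC(=O)C(=C(C)C)C[C@@H]12 | intermediate
13 | 3β,4α-dihydroxyeudesm-7(11)-en-8-one | C[C@@]1(O)[C@@H](O)CC[C@]2(C)CC(=O)C(=C(C)C)C[C@@H]12 | intermediate
14 | angelic acid, (Z)-2-methylbut-2-enoic acid | C/C=C(/C)C(=O)O | starting material
15 | angeloyl 2,4,6-trichlorobenzoyl anhydride (mixed anhydride) | C/C=C(/C)C(=O)OC(=O)c1c(Cl)cc(Cl)cc1Cl | intermediate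
16 | 3β-angeloyloxy-4α-hydroxyeudesm-7(11)-en-8-one | C/C=C(/C)C(=O)O[C@H]1CC[C@]2(C)CC(=O)C(=C(C)C)C[C@H]2[C@]1(C)O | intermediate
17 | 3β-angeloyloxy-11-hydroperoxy-4α-hydroxyeudesm-6-en-8-one (CNP0161122.1) | C/C=C(/C)C(=O)O[C@H]1CC[C@]2(C)CC(=O)C(C(C)(C)OO)=C[C@H]2[C@]1(C)O | target

**Totals**
Total step count: 14
Longest linear sequence: 14 steps (1 to 17; angelic acid 14 enters as purchased)

**Steps most likely to fail**

1. Step 5. The risk is incomplete facial selectivity of oxygen transfer, or some attack at the lactone methylene. The fallback uses hydroxyl-directed oxygen delivery instead of steric control and sets out from the axial alcohol 2. VO(acac)2 (cat.) and t-BuOOH in CH2Cl2 should deliver oxygen to C4=C15 on the face of the 3α-hydroxyl through the vanadate ester, giving 3α-hydroxy-4α,15-epoxyisoalantolactone F1. Dess–Martin oxidation would give 3-oxo-4α,15-epoxyisoalantolactone F2. NaBH4/CeCl3·7H2O in MeOH at −78 °C, by axial hydride delivery anti to the C4–C15 bond, should give 3β-hydroxy-4α,15-epoxyisoalantolactone F3. TBSCl/imidazole in DMF brings this back to the route at 6.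

2. Step 14. The risk is a slow ene reaction at the electron-poor enone, which would let singlet oxygen or the excited sensitiser act on the angelate alkene (competing ene reaction or Z to E isomerisation). The fallback moves the oxygenation ahead of the acylation and sets out from silyl ether 12.
   - Photooxygenation of 12 (O2, tetraphenylporphyrin, light, CH2Cl2) should give 3β-(tert-butyldimethylsilyloxy)-11-hydroperoxy-4α-hydroxyeudesm-6-en-8-one F5.
   - 2-Methoxypropene with catalytic pyridinium p-toluenesulfonate in CH2Cl2 at 0 °C masks the hydroperoxide as the 2-methoxyprop-2-yl peroxyketal F6.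
   - Bu4NF buffered with AcOH in THF removes the silyl group to give the 3β-hydroxy peroxyketal F7.
   - Acylation with mixed anhydride 15 under the conditions of step 13 gives the 3β-angeloyloxy peroxyketal F8.
   - AcOH/THF/H2O at rt releases the hydroperoxide and comes back to the route at 17.

3. Step 13. The risk is isomerisation of the (Z)-2-methylbut-2-enoyl unit to the E (tigloyl) form during activation or acyl transfer, or sluggish acylation of the hindered 3β-hydroxyl next to the quaternary C4. The fallback builds the Z alkene on the ester instead of transferring it and sets out from diol 13. Esterification with 2-[bis(2,2,2-trifluoroethoxy)phosphoryl]propanoic acid (EDC·HCl, DMAP, CH2Cl2) should give the 3β-phosphonopropanoate of 4α-hydroxyeudesm-7(11)-en-8-one F4. Still–Gennari olefination (KN(SiMe3)2, 18-crown-6, THF, −78 °C, then acetaldehyde) should form the Z-trisubstituted enoate and comes back to the route at 16.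

**Further compounds**
F1 | step 5 | 3α-hydroxy-4α,15-epoxyisoalantolactone | C1O[C@@]12[C@H](O)CC[C@]3(C)C[C@H]4OC(=O)C(=C)[C@H]4C[C@@H]23
F2 | step 5 | 3-oxo-4α,15-epoxyisoalantolactone | C1O[C@@]12C(=O)CC[C@]3(C)C[C@H]4OC(=O)C(=C)[C@H]4C[C@@H]23
F3 | step 5 | 3β-hydroxy-4α,15-epoxyisoalantolactone | C1O[C@@]12[C@@H](O)CC[C@]3(C)C[C@H]4OC(=O)C(=C)[C@H]4C[C@@H]23
F4 | step 13 | 3β-{2-[bis(2,2,2-trifluoroethoxy)phosphoryl]propanoyloxy}-4α-hydroxyeudesm-7(11)-en-8-one | CC(C(=O)O[C@H]1CC[C@]2(C)CC(=O)C(=C(C)C)C[C@H]2[C@]1(C)O)P(=O)(OCC(F)(F)F)OCC(F)(F)F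
F5 | step 14 | 3β-(tert-butyldimethylsilyloxy)-11-hydroperoxy-4α-hydroxyeudesm-6-en-8-one | C[C@@]1(O)[C@@H](O[Si](C)(C)C(C)(C)C)CC[C@]2(C)CC(=O)C(C(C)(C)OO)=C[C@@H]12
F6 | step 14 | 3β-(tert-butyldimethylsilyloxy)-4α-hydroxy-11-(2-methoxyprop-2-ylperoxy)eudesm-6-en-8-one | C[C@@]1(O)[C@@H](O[Si](C)(C)C(C)(C)C)CC[C@]2(C)CC(=O)C(C(C)(C)OOC(C)(C)OC)=C[C@@H]12
F7 | step 14 | 3β,4α-dihydroxy-11-(2-methoxyprop-2-ylperoxy)eudesm-6-en-8-one | C[C@@]1(O)[C@@H](O)CC[C@]2(C)CC(=O)C(C(C)(C)OOC(C)(C)OC)=C[C@@H]12
F8 | step 14 | 3β-angeloyloxy-4α-hydroxy-11-(2-methoxyprop-2-ylperoxy)eudesm-6-en-8-one | C/C=C(/C)C(=O)O[C@H]1CC[C@]2(C)CC(=O)C(C(C)(C)OOC(C)(C)OC)=C[C@H]2[C@]1(C)O
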